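**Strategy.** The trans-clerodane core is traced back to (+)-sclareolide through one backbone rearrangement. In a single operation a Lewis acid opens an 8α,9α-epoxy-tetranorlabdane at C9 and drives three consecutive 1,2-shifts (C10 methyl to C9, H-5 to C10, 4β-methyl to C5), ending as the C3=C4 alkene and leaving the 8α-hydroxyl. The step exploits the C9–C10–C5 triad at the ring A/ring B fusion (C20 β, H-10 α, C19 β), which is the labdane axial array moved by one atom. The precursor is the α-epoxide of the C8=C9 alkene with C11–C12 as a silyl-protected hydroxyethyl arm. Rings A and B and the C12–C16 hydroxylactone are elaborated afterwards.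

Key step: step 5

Remark: face selectivities are taken from the usual models for a rigid trans-decalin (attack anti to the axial C19 and C20 methyls) and for acyclic allylic alcohols; the configurations written at C2 (13, 14) and C7 (21–23, 39, 40) are the predicted ones and are erased later.

Step 1
Reactants: 1 (+)-sclareolide
Product: 3 methyl 13,14,15,16-tetranorlabd-8-en-12-oate, via 13,14,15,16-tetranorlabd-8-en-12-oic acid 2 (not isolated)
Conditions: H2SO4 (conc.), MeOH, reflux
Reagents that add atoms: methanol, CO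
Why: Acid-promoted alkyl–oxygen cleavage of the tertiary lactone (E1) with Fischer esterification under equilibrating conditions should favour the tetrasubstituted C8=C9 alkene, the minor C7 and C8(17) isomers being removed by chromatography; no stereocentre is created.

Step 2
Reactants: 3 methyl 13,14,15,16-tetranorlabd-8-en-12-oate
Product: 4 13,14,15,16-tetranorlabd-8-en-12-ol
Conditions: LiAlH4, THF, 0 °C
Reagents that add atoms: none
Why: Hydride reduction of the ester gives the primary alcohol and leaves the hindered tetrasubstituted alkene untouched.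

Step 3
Reactants: 4 13,14,15,16-tetranorlabd-8-en-12-ol
Product: 5 12-(tert-butyldiphenylsilyloxy)-13,14,15,16-tetranorlabd-8-ene
Conditions: t-BuPh2SiCl, imidazole, DMF, rt
Reagents that add atoms: tert-butyl(chloro)diphenylsilane, CC(C)(C)[Si](Cl)(c1ccccc1)c1ccccc1
Why: Silylation of the primary alcohol gives an ether that is inert to Lewis acid, chromium oxidants and amide bases and, unlike an ester at C12, cannot lactonise with the later 8α-hydroxyl.

Step 4
Reactants: 5 12-(tert-butyldiphenylsilyloxy)-13,14,15,16-tetranorlabd-8-ene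
Product: 6 8α,9α-epoxy-12-(tert-butyldiphenylsilyloxy)-13,14,15,16-tetranorlabdane
Conditions: 3-chloroperbenzoic acid, NaHCO3, CH2Cl2, 0 °C
Reagents that add atoms: 3-chloroperbenzoic acid, OOC(=O)c1cccc(Cl)c1
Why: Prilezhaev epoxidation takes place on the α face, opposite the axial C10 methyl, which fixes the 8α,9α-epoxide.

Step 5
Reactants: 6 8α,9α-epoxy-12-(tert-butyldiphenylsilyloxy)-13,14,15,16-tetranorlabdane
Product: 7 12-(tert-butyldiphenylsilyloxy)-13,14,15,16-tetranorclerod-3-en-8α-ol (C19 β on C5, H-10 α, C20 β on C9, C17 β on C8)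
Conditions: BF3·OEt2 (0.3 equiv), CH2Cl2, −78 °C, then Et3N
Reagents that add atoms: none
Why: BF3 binds the epoxide oxygen and the C9–O bond ionises while the axial C10 methyl migrates to C9 antiperiplanar to the leaving oxygen; the 5α-hydrogen then shifts to C10, the axial 4β-methyl shifts to C5, and the C4 cation loses H-3 to give the C3=C4 alkene. The closest known reaction type is the Lewis-acid-induced friedo (backbone, Wagner–Meerwein) rearrangement of 8,9-epoxy drimanes and labdanes to halimane and clerodane skeletons. No ring is formed; the decalin is kept and only C20, one hydrogen and C19 change place. Each new centre (C9, C10, C5) is set by a suprafacial 1,2-shift with inversion at the receiving carbon, so C20 ends β, H-10 α and C19 β, as dictated by the 8α,9α-epoxide and the all-axial array inherited from sclareolide. The step needs ionisation at C9 and not C8, and all three shifts before any proton loss: the antiperiplanar C10–CH3 bond assists only C9–O cleavage, and the silyloxyethyl arm neither withdraws electrons from C9 as an ester would nor can reach C9. The non-basic medium at −78 °C with a late amine quench disfavours elimination at C10 or C5 and pinacol-type ring contraction.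

Step 6
Reactants: 7 12-(tert-butyldiphenylsilyloxy)-13,14,15,16-tetranorclerod-3-en-8α-ol
Product: 9 12-(tert-butyldiphenylsilyloxy)-13,14,15,16-tetranorcleroda-3,7-diene, via 8α-chlorosulfite ester 8 (not isolated)
Conditions: SOCl2, pyridine, CH2Cl2, −40 to 0 °C
Reagents that add atoms: none
Why: The axial 8α-chlorosulfite is antiperiplanar to the axial 7β-hydrogen and C9 is quaternary, so base-mediated E2 elimination should give mainly the C7=C8 alkene without ionisation at C8 and hence without a Wagner–Meerwein shift of C20.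

Step 7
Reactants: 9 12-(tert-butyldiphenylsilyloxy)-13,14,15,16-tetranorcleroda-3,7-diene
Product: 10 12-(tert-butyldiphenylsilyloxy)-13,14,15,16-tetranorcleroda-3,7-diene-2,6-dione
Conditions: CrO3, 3,5-dimethylpyrazole, CH2Cl2, −20 °C
Reagents that add atoms: chromium trioxide, O=[Cr](=O)=O
Why: Allylic oxidation with the CrO3–3,5-dimethylpyrazole complex converts the only ring methylene next to each trisubstituted alkene (C2 and C6) into an enone carbonyl, the other allylic positions being quaternary or methyl.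

Step 8
Reactants: 10 12-(tert-butyldiphenylsilyloxy)-13,14,15,16-tetranorcleroda-3,7-diene-2,6-dione; 11 isobutyric acid
Product: 12 1α-isobutyryloxy-12-(tert-butyldiphenylsilyloxy)-13,14,15,16-tetranorcleroda-3,7-diene-2,6-dione
Conditions: Mn(OAc)3·2H2O, isobutyric acid (excess), benzene, reflux, Dean–Stark
Reagents that add atoms: none
Why: Oxidative α'-acyloxylation of an enone by Mn(OAc)3 in the presence of a carboxylic acid runs through the manganese enolate, which only ring A can form because the ring B enone has a quaternary α' carbon (C5); the ester enters C1 anti to the axial C19 methyl, and the equatorial 1α-ester is also the thermodynamic epimer.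

Step 9
Reactants: 12 1α-isobutyryloxy-12-(tert-butyldiphenylsilyloxy)-13,14,15,16-tetranorcleroda-3,7-diene-2,6-dione
Product: 13 2β-hydroxy-1α-isobutyryloxy-12-(tert-butyldiphenylsilyloxy)-13,14,15,16-tetranorcleroda-3,7-dien-6-one
Conditions: NaBH4 (1.0 equiv), CeCl3·7H2O, MeOH/CH2Cl2, −78 °C
Reagents that add atoms: none
Why: Luche reduction with one equivalent of hydride should select the C2 carbonyl, activated by the neighbouring acyloxy group, over the C6 carbonyl shielded by the quaternary C5; axial attack gives the equatorial 2β-alcohol, a centre removed two steps later.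

Step 10
Reactants: 13 2β-hydroxy-1α-isobutyryloxy-12-(tert-butyldiphenylsilyloxy)-13,14,15,16-tetranorcleroda-3,7-dien-6-one
Product: 14 2β-(phenoxythiocarbonyloxy)-1α-isobutyryloxy-12-(tert-butyldiphenylsilyloxy)-13,14,15,16-tetranorcleroda-3,7-dien-6-one
Conditions: PhOC(S)Cl, pyridine, 4-(dimethylamino)pyridine (cat.), CH2Cl2, 0 °C to rt
Reagents that add atoms: O-phenyl chlorothionoformate, S=C(Cl)Oc1ccccc1
Why: Acylation of the only hydroxyl gives the thionocarbonate needed for radical deoxygenation, and a [3,3]-shift of the thiocarbonyl group is disfavoured because the far allyl terminus C4 is fully substituted.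

Step 11
Reactants: 14 2β-(phenoxythiocarbonyloxy)-1α-isobutyryloxy-12-(tert-butyldiphenylsilyloxy)-13,14,15,16-tetranorcleroda-3,7-dien-6-one
Product: 15 1α-isobutyryloxy-12-(tert-butyldiphenylsilyloxy)-13,14,15,16-tetranorcleroda-3,7-dien-6-one
Conditions: Bu3SnH, azobis(isobutyronitrile) (cat.), toluene, 80 °C
Reagents that add atoms: none
Why: Barton–McCombie deoxygenation generates the C2–C3–C4 allyl radical, which should take hydrogen from Bu3SnH at the less hindered C2 terminus and so restore the C3=C4 alkene, the thiocarbonyl group reacting far faster with stannyl radicals than the hindered enone.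

Step 12
Reactants: 15 1α-isobutyryloxy-12-(tert-butyldiphenylsilyloxy)-13,14,15,16-tetranorcleroda-3,7-dien-6-one
Product: 16 18-hydroxy-1α-isobutyryloxy-12-(tert-butyldiphenylsilyloxy)-13,14,15,16-tetranorcleroda-3,7-dien-6-one
Conditions: SeO2 (0.5 equiv), t-BuOOH, CH2Cl2, 0 °C to rt
Reagents that add atoms: tert-butyl hydroperoxide, CC(C)(C)OO
Why: Riley allylic oxidation (ene reaction, then [2,3]-shift) attacks the allylic position on the more substituted alkene carbon C4, which can only be the C18 methyl because C5 is quaternary, while the electron-poor ring B enone is inert.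

Step 13
Reactants: 16 18-hydroxy-1α-isobutyryloxy-12-(tert-butyldiphenylsilyloxy)-13,14,15,16-tetranorcleroda-3,7-dien-6-one
Product: 19 1α-isobutyryloxy-12-(tert-butyldiphenylsilyloxy)-13,14,15,16-tetranorcleroda-4(18),7-dien-6-one, via 18-sulfonylhydrazine adduct 17 (not isolated), via 18-allylic diazene 18 (not isolated)
Conditions: 2-nitrobenzenesulfonylhydrazide, PPh3, diethyl azodicarboxylate, N-methylmorpholine, −30 °C, then rt
Reagents that add atoms: none
Why: Mitsunobu displacement of the primary allylic alcohol by the sulfonylhydrazide, loss of sulfinic acid and retro-ene extrusion of N2 from the allylic diazene deliver hydrogen to C3 and move the alkene to the exocyclic C4=C18 position (reductive 1,3-transposition of an allylic alcohol).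

Step 14
Reactants: 19 1α-isobutyryloxy-12-(tert-butyldiphenylsilyloxy)-13,14,15,16-tetranorcleroda-4(18),7-dien-6-one
Product: 22 1α-isobutyryloxy-12-(tert-butyldiphenylsilyloxy)-13,14,15,16-tetranorcleroda-4(18),8(17)-diene-6β,7α-diol, via potassium dienolate 20 (not isolated), via 7α-hydroxy-6-ketone 21 (not isolated)
Conditions: KN(SiMe3)2, THF, −78 °C; 2-(benzenesulfonyl)-3-phenyloxaziridine; AcOH; then NaBH4 (excess), MeOH, −78 to −20 °C
Reagents that add atoms: 2-(benzenesulfonyl)-3-phenyloxaziridine, O=S(=O)(c1ccccc1)N1OC1c1ccccc1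
Why: The ring B enone can be deprotonated only at the C17 methyl (C5 and C9 are quaternary); the dienolate is hydroxylated by the oxaziridine at its α carbon C7 from the α face, opposite the axial C19 and C20 methyls, which places the alkene at C8=C17, and borohydride then attacks the C6 ketone from the same open face to give the equatorial 6β-alcohol (enolate hydroxylation followed by ketone reduction).

Step 15
Reactants: 22 1α-isobutyryloxy-12-(tert-butyldiphenylsilyloxy)-13,14,15,16-tetranorcleroda-4(18),8(17)-diene-6β,7α-diol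
Product: 23 1α-isobutyryloxy-6β,7α-isopropylidenedioxy-12-(tert-butyldiphenylsilyloxy)-13,14,15,16-tetranorcleroda-4(18),8(17)-diene
Conditions: 2-methoxypropene, pyridinium p-toluenesulfonate (cat.), CH2Cl2, 0 °C
Reagents that add atoms: 2-methoxypropene, C=C(C)OC
Why: Acid-catalysed transacetalisation ties the trans-diequatorial diol into an isopropylidene acetal, so that neither hydroxyl interferes with the oxidations and the hydroxyl-directed epoxidation that follow.

Step 16
Reactants: 23 1α-isobutyryloxy-6β,7α-isopropylidenedioxy-12-(tert-butyldiphenylsilyloxy)-13,14,15,16-tetranorcleroda-4(18),8(17)-diene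
Product: 24 1α-isobutyryloxy-6β,7α-isopropylidenedioxy-13,14,15,16-tetranorcleroda-4(18),8(17)-dien-12-ol
Conditions: Bu4NF, AcOH, THF, rt
Reagents that add atoms: none
Why: Fluoride cleaves the silicon–oxygen bond of the primary silyl ether, acetic acid buffering the medium so that the isobutyrate is not attacked.

Step 17
Reactants: 24 1α-isobutyryloxy-6β,7α-isopropylidenedioxy-13,14,15,16-tetranorcleroda-4(18),8(17)-dien-12-ol
Product: 25 1α-isobutyryloxy-6β,7α-isopropylidenedioxy-13,14,15,16-tetranorcleroda-4(18),8(17)-dien-12-al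
Conditions: Dess–Martin periodinane, NaHCO3, CH2Cl2, 0 °C to rt
Reagents that add atoms: none
Why: Dess–Martin oxidation converts the primary alcohol into the aldehyde under buffered conditions that leave the acetal and the ester intact.

Step 18
Reactants: 26 3-bromobut-3-en-1-ol
Product: 27 (3-bromobut-3-enyloxy)(tert-butyl)dimethylsilane
Conditions: t-BuMe2SiCl, imidazole, CH2Cl2, rt
Reagents that add atoms: tert-butyl(chloro)dimethylsilane, CC(C)(C)[Si](C)(C)Cl
Why: Silylation protects the C15 hydroxyl of the four-carbon unit, whose alkene terminus will become C16 and whose silyloxyethyl arm will become C14–C15.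

Step 19
Reactants: 25 1α-isobutyryloxy-6β,7α-isopropylidenedioxy-13,14,15,16-tetranorcleroda-4(18),8(17)-dien-12-al; 27 (3-bromobut-3-enyloxy)(tert-butyl)dimethylsilane
Product: 29 (12RS)-15-(tert-butyldimethylsilyloxy)-1α-isobutyryloxy-6β,7α-isopropylidenedioxycleroda-4(18),8(17),13(16)-trien-12-ol, via alkenylchromium dichloride 28 (not isolated)
Conditions: CrCl2, NiCl2 (cat.), DMSO, rt
Reagents that add atoms: none
Why: Nozaki–Hiyama–Kishi coupling: the alkenylchromium reagent formed from the bromide under nickel catalysis adds only to the aldehyde and leaves the ester, acetal and alkenes untouched; both C12 epimers form and converge in the next step.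

Step 20
Reactants: 29 (12RS)-15-(tert-butyldimethylsilyloxy)-1α-isobutyryloxy-6β,7α-isopropylidenedioxycleroda-4(18),8(17),13(16)-trien-12-ol
Product: 30 15-(tert-butyldimethylsilyloxy)-1α-isobutyryloxy-6β,7α-isopropylidenedioxycleroda-4(18),8(17),13(16)-trien-12-one
Conditions: Dess–Martin periodinane, NaHCO3, CH2Cl2, 0 °C
Reagents that add atoms: none
Why: Dess–Martin oxidation of the allylic alcohol erases the C12 centre and gives the α-methylene ketone for a reagent-controlled reduction.

Step 21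
Reactants: 30 15-(tert-butyldimethylsilyloxy)-1α-isobutyryloxy-6β,7α-isopropylidenedioxycleroda-4(18),8(17),13(16)-trien-12-one
Product: 31 (12R)-15-(tert-butyldimethylsilyloxy)-1α-isobutyryloxy-6β,7α-isopropylidenedioxycleroda-4(18),8(17),13(16)-trien-12-ol
Conditions: (S)-2-methyl-CBS-oxazaborolidine (cat.), catecholborane, toluene, −78 °C
Reagents that add atoms: none
Why: Corey–Bakshi–Shibata reduction: with the (S)-oxazaborolidine the 1,1-disubstituted alkenyl group acts as the large substituent and the C11 methylene as the small one, so hydride should be delivered to give the 12R alcohol, and catecholborane at −78 °C does not hydroborate the alkenes.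

Step 22
Reactants: 31 (12R)-15-(tert-butyldimethylsilyloxy)-1α-isobutyryloxy-6β,7α-isopropylidenedioxycleroda-4(18),8(17),13(16)-trien-12-ol
Product: 32 (12R,13S)-13,16-epoxy-15-(tert-butyldimethylsilyloxy)-1α-isobutyryloxy-6β,7α-isopropylidenedioxycleroda-4(18),8(17)-dien-12-ol
Conditions: VO(acac)2 (cat.), t-BuOOH, CH2Cl2, 0 °C to rt
Reagents that add atoms: tert-butyl hydroperoxide, CC(C)(C)OO
Why: Hydroxyl-directed vanadium-catalysed epoxidation touches only the allylic alcohol alkene and, for an alkene substituted at C13 (allylic 1,2-strain), should give the erythro epoxy alcohol, which with 12R corresponds to 13S.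

Step 23
Reactants: 32 (12R,13S)-13,16-epoxy-15-(tert-butyldimethylsilyloxy)-1α-isobutyryloxy-6β,7α-isopropylidenedioxycleroda-4(18),8(17)-dien-12-ol; 33 tiglic acid
Product: 35 (12R,13S)-13,16-epoxy-15-(tert-butyldimethylsilyloxy)-1α-isobutyryloxy-6β,7α-isopropylidenedioxy-12-tigloyloxycleroda-4(18),8(17)-diene, via tiglic trichlorobenzoic anhydride 34 (not isolated)
Conditions: 2,4,6-trichlorobenzoyl chloride, Et3N, THF, rt; then 32, 4-(dimethylamino)pyridine, toluene, rt
Reagents that add atoms: none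
Why: Yamaguchi esterification through the mixed anhydride acylates the hindered secondary C12 hydroxyl under base-only conditions that leave the epoxide intact, and the E geometry of the tiglate is kept.

Step 24
Reactants: 35 (12R,13S)-13,16-epoxy-15-(tert-butyldimethylsilyloxy)-1α-isobutyryloxy-6β,7α-isopropylidenedioxy-12-tigloyloxycleroda-4(18),8(17)-diene
Product: 36 (12R,13S)-13,16-epoxy-1α-isobutyryloxy-6β,7α-isopropylidenedioxy-12-tigloyloxycleroda-4(18),8(17)-dien-15-ol
Conditions: Bu4NF, AcOH, THF, 0 °C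
Reagents that add atoms: none
Why: Buffered fluoride removes the primary silyl ether, and the cold, non-acidic medium should not promote the acid-dependent closure of the freed alcohol onto the epoxide, so the crude epoxy alcohol can be oxidised directly.

Step 25
Reactants: 36 (12R,13S)-13,16-epoxy-1α-isobutyryloxy-6β,7α-isopropylidenedioxy-12-tigloyloxycleroda-4(18),8(17)-dien-15-ol
Product: 39 (12R,13S)-13-hydroxy-1α-isobutyryloxy-6β,7α-isopropylidenedioxy-12-tigloyloxycleroda-4(18),8(17)-dien-15,16-olide, via 15-aldehyde 37 (not isolated), via 13,16-epoxy-15-oic acid 38 (not isolated)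
Conditions: 2,2,6,6-tetramethylpiperidin-1-oxyl (cat.), PhI(OAc)2, MeCN/pH 7 phosphate buffer, rt to 40 °C
Reagents that add atoms: water, O
Why: Oxoammonium oxidation takes the primary alcohol through the aldehyde to the acid, whose carboxyl group, acting as internal acid and nucleophile, opens the β,γ-epoxide at the unsubstituted C16 (the known lactonisation of β,γ-epoxy acids to β-hydroxy-γ-lactones) without breaking the C13–O bond, so 13S is kept.

Step 26
Reactants: 39 (12R,13S)-13-hydroxy-1α-isobutyryloxy-6β,7α-isopropylidenedioxy-12-tigloyloxycleroda-4(18),8(17)-dien-15,16-olide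
Product: 40 (12R,13S)-6β,7α,13-trihydroxy-1α-isobutyryloxy-12-tigloyloxycleroda-4(18),8(17)-dien-15,16-olide
Conditions: AcOH/H2O/THF, rt
Reagents that add atoms: none
Why: Mild aqueous acid hydrolyses the strained trans-fused isopropylidene acetal, while both esters, the lactone and the tertiary alcohol are stable.

Step 27
Reactants: 40 (12R,13S)-6β,7α,13-trihydroxy-1α-isobutyryloxy-12-tigloyloxycleroda-4(18),8(17)-dien-15,16-olide
Product: 41 CNP0182744.1, (12R,13S)-6β,13-dihydroxy-1α-isobutyryloxy-7-oxo-12-tigloyloxycleroda-4(18),8(17)-dien-15,16-olide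
Conditions: MnO2 (activated, excess), CH2Cl2, rt
Reagents that add atoms: none
Why: MnO2 oxidises only the allylic C7 hydroxyl, whose axial C–H overlaps with the C8=C17 π bond, and leaves the saturated C6 and tertiary C13 hydroxyls, giving the α-methylene ketone under neutral conditions that avoid enolisation of the 6-hydroxy ketone.

**Compound list**

1 | (+)-sclareolide | CC1(C)CCC[C@@]2(C)[C@H]1CC[C@@]3(C)OC(=O)C[C@H]23 | starting material
2 | 13,14,15,16-tetranorlabd-8-en-12-oic acid | CC1(C)CCC[C@@]2(C)[C@H]1CCC(C)=C2CC(=O)O | intermediate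
3 | methyl 13,14,15,16-tetranorlabd-8-en-12-oate | CC1(C)CCC[C@@]2(C)[C@H]1CCC(C)=C2CC(=O)OC | intermediate
4 | 13,14,15,16-tetranorlabd-8-en-12-ol | CC1(C)CCC[C@@]2(C)[C@H]1CCC(C)=C2CCO | intermediate
5 | 12-(tert-butyldiphenylsilyloxy)-13,14,15,16-tetranorlabd-8-ene | CC1(C)CCC[C@@]2(C)[C@H]1CCC(C)=C2CCO[Si](c5ccccc5)(c6ccccc6)C(C)(C)C | intermediate
6 | 8α,9α-epoxy-12-(tert-butyldiphenylsilyloxy)-13,14,15,16-tetranorlabdane | CC1(C)CCC[C@@]2(C)[C@H]1CC[C@@]3(C)O[C@@]23CCO[Si](c5ccccc5)(c6ccccc6)C(C)(C)C | intermediate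
7 | 12-(tert-butyldiphenylsilyloxy)-13,14,15,16-tetranorclerod-3-en-8α-ol | CC1=CCC[C@@H]2[C@]1(C)CC[C@@](C)(O)[C@@]2(C)CCO[Si](c5ccccc5)(c6ccccc6)C(C)(C)C | intermediate
8 | 8α-chlorosulfite ester of 7 | CC1=CCC[C@@H]2[C@]1(C)CC[C@@](C)(OS(=O)Cl)[C@@]2(C)CCO[Si](c5ccccc5)(c6ccccc6)C(C)(C)C | intermediate
9 | 12-(tert-butyldiphenylsilyloxy)-13,14,15,16-tetranorcleroda-3,7-diene | CC1=CCC[C@@H]2[C@]1(C)CC=C(C)[C@@]2(C)CCO[Si](c5ccccc5)(c6ccccc6)C(C)(C)C | intermediate
10 | 12-(tert-butyldiphenylsilyloxy)-13,14,15,16-tetranorcleroda-3,7-diene-2,6-dione | CC1=CC(=O)C[C@@H]2[C@]1(C)C(=O)C=C(C)[C@@]2(C)CCO[Si](c5ccccc5)(c6ccccc6)C(C)(C)C | intermediate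
11 | isobutyric acid | CC(C)C(=O)O | starting material
12 | 1α-isobutyryloxy-12-(tert-butyldiphenylsilyloxy)-13,14,15,16-tetranorcleroda-3,7-diene-2,6-dione | CC1=CC(=O)[C@H](OC(=O)C(C)C)[C@@H]2[C@]1(C)C(=O)C=C(C)[C@@]2(C)CCO[Si](c5ccccc5)(c6ccccc6)C(C)(C)C | intermediate
13 | 2β-hydroxy-1α-isobutyryloxy-12-(tert-butyldiphenylsilyloxy)-13,14,15,16-tetranorcleroda-3,7-dien-6-one | CC1=C[C@@H](O)[C@H](OC(=O)C(C)C)[C@@H]2[C@]1(C)C(=O)C=C(C)[C@@]2(C)CCO[Si](c5ccccc5)(c6ccccc6)C(C)(C)C | intermediate
14 | 2β-(phenoxythiocarbonyloxy)-1α-isobutyryloxy-12-(tert-butyldiphenylsilyloxy)-13,14,15,16-tetranorcleroda-3,7-dien-6-one | CC1=C[C@@H](OC(=S)Oc7ccccc7)[C@H](OC(=O)C(C)C)[C@@H]2[C@]1(C)C(=O)C=C(C)[C@@]2(C)CCO[Si](c5ccccc5)(c6ccccc6)C(C)(C)C | intermediate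
15 | 1α-isobutyryloxy-12-(tert-butyldiphenylsilyloxy)-13,14,15,16-tetranorcleroda-3,7-dien-6-one | CC1=CC[C@H](OC(=O)C(C)C)[C@@H]2[C@]1(C)C(=O)C=C(C)[C@@]2(C)CCO[Si](c5ccccc5)(c6ccccc6)C(C)(C)C | intermediate
16 | 18-hydroxy-1α-isobutyryloxy-12-(tert-butyldiphenylsilyloxy)-13,14,15,16-tetranorcleroda-3,7-dien-6-one | OCC1=CC[C@H](OC(=O)C(C)C)[C@@H]2[C@]1(C)C(=O)C=C(C)[C@@]2(C)CCO[Si](c5ccccc5)(c6ccccc6)C(C)(C)C | intermediate
17 | 18-[1-(2-nitrobenzenesulfonyl)hydrazin-1-yl] analogue of 16 (Mitsunobu adduct) | NN(CC1=CC[C@H](OC(=O)C(C)C)[C@@H]2[C@]1(C)C(=O)C=C(C)[C@@]2(C)CCO[Si](c5ccccc5)(c6ccccc6)C(C)(C)C)S(=O)(=O)c7ccccc7[N+](=O)[O-] | intermediate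
18 | 18-diazenyl analogue of 16 (allylic diazene) | N=NCC1=CC[C@H](OC(=O)C(C)C)[C@@H]2[C@]1(C)C(=O)C=C(C)[C@@]2(C)CCO[Si](c5ccccc5)(c6ccccc6)C(C)(C)C | intermediate
19 | 1α-isobutyryloxy-12-(tert-butyldiphenylsilyloxy)-13,14,15,16-tetranorcleroda-4(18),7-dien-6-one | C=C1CC[C@H](OC(=O)C(C)C)[C@@H]2[C@]1(C)C(=O)C=C(C)[C@@]2(C)CCO[Si](c5ccccc5)(c6ccccc6)C(C)(C)C | intermediate
20 | potassium dienolate of 19 (6-olate of the 4(18),6,8(17)-triene) | C=C1CC[C@H](OC(=O)C(C)C)[C@@H]2[C@]1(C)C([O-])=CC(=C)[C@@]2(C)CCO[Si](c5ccccc5)(c6ccccc6)C(C)(C)C.[K+] | intermediate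
21 | 7α-hydroxy-1α-isobutyryloxy-12-(tert-butyldiphenylsilyloxy)-13,14,15,16-tetranorcleroda-4(18),8(17)-dien-6-one | C=C1CC[C@H](OC(=O)C(C)C)[C@@H]2[C@]1(C)C(=O)[C@@H](O)C(=C)[C@@]2(C)CCO[Si](c5ccccc5)(c6ccccc6)C(C)(C)C | intermediate
22 | 1α-isobutyryloxy-12-(tert-butyldiphenylsilyloxy)-13,14,15,16-tetranorcleroda-4(18),8(17)-diene-6β,7α-diol | C=C1CC[C@H](OC(=O)C(C)C)[C@@H]2[C@]1(C)[C@H](O)[C@@H](O)C(=C)[C@@]2(C)CCO[Si](c5ccccc5)(c6ccccc6)C(C)(C)C | intermediate
23 | 1α-isobutyryloxy-6β,7α-isopropylidenedioxy-12-(tert-butyldiphenylsilyloxy)-13,14,15,16-tetranorcleroda-4(18),8(17)-diene | C=C1CC[C@H](OC(=O)C(C)C)[C@@H]2[C@]1(C)[C@H](OC(C)(C)O3)[C@@H]3C(=C)[C@@]2(C)CCO[Si](c5ccccc5)(c6ccccc6)C(C)(C)C | intermediate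
24 | 1α-isobutyryloxy-6β,7α-isopropylidenedioxy-13,14,15,16-tetranorcleroda-4(18),8(17)-dien-12-ol | C=C1CC[C@H](OC(=O)C(C)C)[C@@H]2[C@]1(C)[C@H](OC(C)(C)O3)[C@@H]3C(=C)[C@@]2(C)CCO | intermediate
25 | 1α-isobutyryloxy-6β,7α-isopropylidenedioxy-13,14,15,16-tetranorcleroda-4(18),8(17)-dien-12-al | C=C1CC[C@H](OC(=O)C(C)C)[C@@H]2[C@]1(C)[C@H](OC(C)(C)O3)[C@@H]3C(=C)[C@@]2(C)CC=O | intermediate
26 | 3-bromobut-3-en-1-ol | C=C(Br)CCO | starting material
27 | (3-bromobut-3-enyloxy)(tert-butyl)dimethylsilane | C=C(Br)CCO[Si](C)(C)C(C)(C)C | intermediate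
28 | dichloro[4-(tert-butyldimethylsilyloxy)but-1-en-2-yl]chromium | C=C([Cr](Cl)Cl)CCO[Si](C)(C)C(C)(C)C | intermediate
29 | (12RS)-15-(tert-butyldimethylsilyloxy)-1α-isobutyryloxy-6β,7α-isopropylidenedioxycleroda-4(18),8(17),13(16)-trien-12-ol | C=C1CC[C@H](OC(=O)C(C)C)[C@@H]2[C@]1(C)[C@H](OC(C)(C)O3)[C@@H]3C(=C)[C@@]2(C)CC(O)C(=C)CCO[Si](C)(C)C(C)(C)C | intermediate
30 | 15-(tert-butyldimethylsilyloxy)-1α-isobutyryloxy-6β,7α-isopropylidenedioxycleroda-4(18),8(17),13(16)-trien-12-one | C=C1CC[C@H](OC(=O)C(C)C)[C@@H]2[C@]1(C)[C@H](OC(C)(C)O3)[C@@H]3C(=C)[C@@]2(C)CC(=O)C(=C)CCO[Si](C)(C)C(C)(C)C | intermediate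
31 | (12R)-15-(tert-butyldimethylsilyloxy)-1α-isobutyryloxy-6β,7α-isopropylidenedioxycleroda-4(18),8(17),13(16)-trien-12-ol | C=C1CC[C@H](OC(=O)C(C)C)[C@@H]2[C@]1(C)[C@H](OC(C)(C)O3)[C@@H]3C(=C)[C@@]2(C)C[C@@H](O)C(=C)CCO[Si](C)(C)C(C)(C)C | intermediate
32 | (12R,13S)-13,16-epoxy-15-(tert-butyldimethylsilyloxy)-1α-isobutyryloxy-6β,7α-isopropylidenedioxycleroda-4(18),8(17)-dien-12-ol | C=C1CC[C@H](OC(=O)C(C)C)[C@@H]2[C@]1(C)[C@H](OC(C)(C)O3)[C@@H]3C(=C)[C@@]2(C)C[C@@H](O)[C@]4(CCO[Si](C)(C)C(C)(C)C)CO4 | intermediate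
33 | tiglic acid | C/C=C(\C)C(=O)O | starting material
34 | tiglic 2,4,6-trichlorobenzoic anhydride | C/C=C(\C)C(=O)OC(=O)c1c(Cl)cc(Cl)cc1Cl | intermediate
35 | (12R,13S)-13,16-epoxy-15-(tert-butyldimethylsilyloxy)-1α-isobutyryloxy-6β,7α-isopropylidenedioxy-12-tigloyloxycleroda-4(18),8(17)-diene | C=C1CC[C@H](OC(=O)C(C)C)[C@@H]2[C@]1(C)[C@H](OC(C)(C)O3)[C@@H]3C(=C)[C@@]2(C)C[C@@H](OC(=O)/C(C)=C/C)[C@]4(CCO[Si](C)(C)C(C)(C)C)CO4 | intermediate
36 | (12R,13S)-13,16-epoxy-1α-isobutyryloxy-6β,7α-isopropylidenedioxy-12-tigloyloxycleroda-4(18),8(17)-dien-15-ol | C=C1CC[C@H](OC(=O)C(C)C)[C@@H]2[C@]1(C)[C@H](OC(C)(C)O3)[C@@H]3C(=C)[C@@]2(C)C[C@@H](OC(=O)/C(C)=C/C)[C@]4(CCO)CO4 | intermediate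
37 | (12R,13S)-13,16-epoxy-1α-isobutyryloxy-6β,7α-isopropylidenedioxy-12-tigloyloxycleroda-4(18),8(17)-dien-15-al | C=C1CC[C@H](OC(=O)C(C)C)[C@@H]2[C@]1(C)[C@H](OC(C)(C)O3)[C@@H]3C(=C)[C@@]2(C)C[C@@H](OC(=O)/C(C)=C/C)[C@]4(CC=O)CO4 | intermediate
38 | (12R,13S)-13,16-epoxy-1α-isobutyryloxy-6β,7α-isopropylidenedioxy-12-tigloyloxycleroda-4(18),8(17)-dien-15-oic acid | C=C1CC[C@H](OC(=O)C(C)C)[C@@H]2[C@]1(C)[C@H](OC(C)(C)O3)[C@@H]3C(=C)[C@@]2(C)C[C@@H](OC(=O)/C(C)=C/C)[C@]4(CC(=O)O)CO4 | intermediate
39 | (12R,13S)-13-hydroxy-1α-isobutyryloxy-6β,7α-isopropylidenedioxy-12-tigloyloxycleroda-4(18),8(17)-dien-15,16-olide | C=C1CC[C@H](OC(=O)C(C)C)[C@@H]2[C@]1(C)[C@H](OC(C)(C)O3)[C@@H]3C(=C)[C@@]2(C)C[C@@H](OC(=O)/C(C)=C/C)[C@@]4(O)COC(=O)C4 | intermediate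
40 | (12R,13S)-6β,7α,13-trihydroxy-1α-isobutyryloxy-12-tigloyloxycleroda-4(18),8(17)-dien-15,16-olide | C=C1CC[C@H](OC(=O)C(C)C)[C@@H]2[C@]1(C)[C@H](O)[C@@H](O)C(=C)[C@@]2(C)C[C@@H](OC(=O)/C(C)=C/C)[C@@]4(O)COC(=O)C4 | intermediate
41 | CNP0182744.1, (12R,13S)-6β,13-dihydroxy-1α-isobutyryloxy-7-oxo-12-tigloyloxycleroda-4(18),8(17)-dien-15,16-olide | C=C1CC[C@H](OC(=O)C(C)C)[C@@H]2[C@]1(C)[C@H](O)C(=O)C(=C)[C@@]2(C)C[C@@H](OC(=O)/C(C)=C/C)[C@@]1(O)COC(=O)C1 | target

**Step count.** Total: 27 steps. Longest linear sequence: 26 steps (steps 1–17 and 19–27 from (+)-sclareolide; step 18 prepares the side-chain bromide).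

**Steps most likely to fail**

Step 5. The cascade may stop by proton loss from the C10 or C5 cation after only one or two shifts, or the epoxide may ionise at C8 and contract ring B. The fallback changes the trigger from an epoxide–Lewis acid pair to a bromonium ion. It sets out from alkene 5: N-bromosuccinimide in hexafluoroisopropanol at −20 °C should form the α-bromonium ion, whose opening at C9 is again assisted by the antiperiplanar C10 methyl, and the same three shifts should end as 8α-bromo-12-(tert-butyldiphenylsilyloxy)-13,14,15,16-tetranorclerod-3-ene F1. Dehydrobromination of this axial tertiary bromide with 1,8-diazabicyclo[5.4.0]undec-7-ene in toluene at 80 °C (antiperiplanar H-7β) returns to the route at diene 9.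

Step 14. The oxidant may attack the terminal C17 carbon of the dienolate, or the α-hydroxy ketone may enolise further and drift to the conjugated diosphenol before it is reduced. The fallback avoids enolate chemistry and sets out from enone 19. Weitz–Scheffer epoxidation (t-BuOOH, benzyltrimethylammonium hydroxide, THF, 0 °C) should add peroxide to C8 from the α face and give 7α,8α-epoxy-1α-isobutyryloxy-12-(tert-butyldiphenylsilyloxy)-13,14,15,16-tetranorclerod-4(18)-en-6-one F2. Reduction with NaBH4 and CeCl3·7H2O in MeOH at −40 °C (hydride from the α face) gives 7α,8α-epoxy-1α-isobutyryloxy-12-(tert-butyldiphenylsilyloxy)-13,14,15,16-tetranorclerod-4(18)-en-6β-ol F3. Cp2TiCl (trivalent titanium, made from Cp2TiCl2 and manganese dust, THF, rt) then opens the epoxide homolytically at C8, and the tertiary radical loses a C17 hydrogen, which returns to the route at diol 22.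

Step 8. Acetate instead of isobutyrate may be transferred from the manganese carboxylate, or the ring B enone may be oxidised through its dienol. The fallback replaces oxidative acyloxylation by enolate hydroxylation and acylation and sets out from dione 10. Kinetic deprotonation at C1 with LiN(SiMe3)2 (THF, −78 °C; only ring A has α' hydrogens) and hydroxylation with 2-(benzenesulfonyl)-3-phenyloxaziridine from the α face should give 1α-hydroxy-12-(tert-butyldiphenylsilyloxy)-13,14,15,16-tetranorcleroda-3,7-diene-2,6-dione F4. Acylation with isobutyryl chloride, pyridine and 4-(dimethylamino)pyridine in CH2Cl2 returns to the route at 12.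

Further compounds
F1 | step 5 | 8α-bromo-12-(tert-butyldiphenylsilyloxy)-13,14,15,16-tetranorclerod-3-ene | CC1=CCC[C@@H]2[C@]1(C)CC[C@@](C)(Br)[C@@]2(C)CCO[Si](c5ccccc5)(c6ccccc6)C(C)(C)C
F2 | step 14 | 7α,8α-epoxy-1α-isobutyryloxy-12-(tert-butyldiphenylsilyloxy)-13,14,15,16-tetranorclerod-4(18)-en-6-one | C=C1CC[C@H](OC(=O)C(C)C)[C@@H]2[C@]1(C)C(=O)[C@@H](O3)[C@]3(C)[C@@]2(C)CCO[Si](c5ccccc5)(c6ccccc6)C(C)(C)C
F3 | step 14 | 7α,8α-epoxy-1α-isobutyryloxy-12-(tert-butyldiphenylsilyloxy)-13,14,15,16-tetranorclerod-4(18)-en-6β-ol | C=C1CC[C@H](OC(=O)C(C)C)[C@@H]2[C@]1(C)[C@H](O)[C@@H](O3)[C@]3(C)[C@@]2(C)CCO[Si](c5ccccc5)(c6ccccc6)C(C)(C)C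
F4 | step 8 | 1α-hydroxy-12-(tert-butyldiphenylsilyloxy)-13,14,15,16-tetranorcleroda-3,7-diene-2,6-dione | CC1=CC(=O)[C@H](O)[C@@H]2[C@]1(C)C(=O)C=C(C)[C@@]2(C)CCO[Si](c5ccccc5)(c6ccccc6)C(C)(C)C
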